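**Strategy.** The ten-membered carbocycle (C1–C10, germacrane numbering) is opened at C7–C8. The array C13=C11–C7–C8–O, in which the exocyclic methylene of the γ-lactone is homoallylic to the C8 carbinol, is the retron of an aldehyde allylation with allylic transposition. The precursor is therefore an open-chain 3-(bromomethyl)butenolide whose C6 carries the (2Z,4Z)-dienyl epoxide chain ending in the C8 aldehyde. CrCl2 converts the bromide into an allylchromium that attacks the aldehyde through C7: one operation closes the ring, sets C7 and C8 and unveils the α-methylene lactone. The seco chain comes from Sonogashira union of a Z-iodoalkenyl butenolide with an epoxy alkyne; the C8 ester is installed last with inversion.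

Key step: step 21

Remark: germacrane numbering is used for the skeleton (ring C1–C10, lactone carbons C11–C13, methyls C14 on C10 and C15 on C4). The cyclisation is assumed to follow the closed chair transition state that this reagent class shows in intermolecular allylations; this predicts the 8S carbinol, and the opposite outcome is covered by the first fallback.

**Acid side chain**

Step 1
Reactants: 1 (E)-2-methylbut-2-en-1-ol (tiglyl alcohol)
Product: 2 ((2R,3R)-2,3-dimethyloxiran-2-yl)methanol
Conditions: Ti(OiPr)4 (cat.), D-(−)-diisopropyl tartrate, t-BuOOH, 4 Å MS, CH2Cl2, −20 °C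
Reagents that add atoms: tert-butyl hydroperoxide, CC(C)(C)OO
Why: Sharpless asymmetric epoxidation, in which the Ti–D-(−)-tartrate–peroxide complex binds the allylic hydroxyl and delivers oxygen to one face of the E alkene, sets both epoxide carbons as (2R,3R), the mirror image of the (2S,3S) product that L-(+)-tartrate gives with E-allylic alcohols.

Step 2
Reactants: 2 ((2R,3R)-2,3-dimethyloxiran-2-yl)methanol
Product: 3 (2S,3R)-2,3-dimethyloxirane-2-carboxylic acid
Conditions: RuCl3 hydrate (cat.), NaIO4, EtOAc/MeCN/H2O, 0 °C to rt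
Reagents that add atoms: water, O
Why: RuO4 generated catalytically (Sharpless oxidation) takes the primary alcohol through the aldehyde hydrate to the acid without touching the epoxide, so both stereocentres are kept (C2 becomes S only through the change in priorities).

**Fragment B: epoxy alkyne (C1–C3, C8–C10, C14)**

Step 3
Reactants: 4 but-3-yn-1-ol
Product: 5 1-[(but-3-yn-1-yloxy)methyl]-4-methoxybenzene
Conditions: NaH, PMBCl, n-Bu4NI (cat.), THF, 0 °C to rt
Reagents that add atoms: 4-methoxybenzyl chloride, COc1ccc(CCl)cc1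
Why: Williamson etherification, in which the sodium alkoxide (the alkyne C–H is far less acidic) displaces chloride from the benzylic halide.

Step 4
Reactants: 5 1-[(but-3-yn-1-yloxy)methyl]-4-methoxybenzene
Product: 7 (E)-5-[(4-methoxybenzyl)oxy]-3-methylpent-2-en-1-ol, via alkenylalane 6 (not isolated)
Conditions: Me3Al, Cp2ZrCl2 (cat.), CH2Cl2, 0 °C to rt; then (CH2O)n, THF, rt; aq. potassium sodium tartrate
Reagents that add atoms: trimethylaluminium, C[Al](C)C; paraformaldehyde (formaldehyde unit), C=O
Why: Zirconium-catalysed carboalumination (Negishi) adds Me–Al syn across the terminal alkyne with methyl on the internal carbon, and hydroxymethylation of the alkenyl–Al bond with retention fixes the E geometry (CH2OH cis to CH3).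

Step 5
Reactants: 7 (E)-5-[(4-methoxybenzyl)oxy]-3-methylpent-2-en-1-ol
Product: 8 ((2R,3R)-3-{2-[(4-methoxybenzyl)oxy]ethyl}-3-methyloxiran-2-yl)methanol
Conditions: Ti(OiPr)4 (cat.), D-(−)-diethyl tartrate, t-BuOOH, 4 Å MS, CH2Cl2, −20 °C
Reagents that add atoms: tert-butyl hydroperoxide, CC(C)(C)OO
Why: Sharpless asymmetric epoxidation with D-(−)-tartrate sets C1 and C10 (both R) on the E-3,3-disubstituted allylic alcohol, the enantiomeric sense to the (2S,3S) outcome of L-(+)-tartrate with geraniol-type substrates.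

Step 6
Reactants: 8 ((2R,3R)-3-{2-[(4-methoxybenzyl)oxy]ethyl}-3-methyloxiran-2-yl)methanol
Product: 9 (2S,3R)-3-{2-[(4-methoxybenzyl)oxy]ethyl}-3-methyloxirane-2-carbaldehyde
Conditions: Dess–Martin periodinane, NaHCO3, CH2Cl2, 0 °C to rt
Reagents that add atoms: none
Why: Buffered Dess–Martin oxidation should give the α,β-epoxy aldehyde without epimerisation or epoxide opening (the descriptor changes only by priority).

Step 7
Reactants: 9 (2S,3R)-3-{2-[(4-methoxybenzyl)oxy]ethyl}-3-methyloxirane-2-carbaldehyde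
Product: 10 (2R,3R)-3-ethynyl-2-{2-[(4-methoxybenzyl)oxy]ethyl}-2-methyloxirane
Conditions: dimethyl (1-diazo-2-oxopropyl)phosphonate, K2CO3, MeOH, 0 °C to rt
Reagents that add atoms: dimethyl (1-diazo-2-oxopropyl)phosphonate, CC(=O)C(=[N+]=[N-])P(=O)(OC)OC
Why: Ohira–Bestmann (Seyferth–Gilbert) homologation, in which the diazomethylphosphonate anion adds to the aldehyde and the resulting alkylidene carbene rearranges to the terminal alkyne, is mild enough for the epoxide and leaves its stereocentres untouched.

**Fragment A: Z-iodoalkenyl butenolide (C4–C7, C11–C13, C15)**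

Step 8
Reactants: 11 acrolein; 12 prop-1-yn-1-ylmagnesium bromide
Product: 13 rac-hex-1-en-4-yn-3-ol
Conditions: THF, −78 °C to 0 °C; aq. NH4Cl
Reagents that add atoms: none
Why: 1,2-Addition of an alkynyl Grignard reagent to the enal at low temperature gives the racemic vinyl propynyl carbinol.

Step 9
Reactants: 13 rac-hex-1-en-4-yn-3-ol
Product: 14 (S)-hex-1-en-4-yn-3-ol
Conditions: Ti(OiPr)4, L-(+)-diisopropyl tartrate, t-BuOOH (0.6 equiv), 4 Å MS, CH2Cl2, −20 °C
Reagents that add atoms: none
Why: In this Sharpless kinetic resolution the (R)-carbinol, whose propynyl group lies on the alkene face opposite to oxygen delivery by the Ti–L-(+)-tartrate complex, is epoxidised much faster, so the (S)-enantiomer should be recovered at slightly more than half conversion and fixes C6.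

Step 10
Reactants: 14 (S)-hex-1-en-4-yn-3-ol
Product: 16 (3S,4Z)-4-iodohexa-1,4-dien-3-ol, via cyclic alkenylalanate 15 (not isolated)
Conditions: NaAlH2(OCH2CH2OMe)2 (Red-Al), THF, 0 °C to rt; EtOAc; then iodine, −78 °C to 0 °C
Reagents that add atoms: iodine, [I][I]
Why: Hydroxyl-directed trans-hydroalumination of the propargylic alcohol puts hydride on the proximal carbon (C5) and aluminium on the distal one (C4), and iodinolysis with retention gives the Z-iodoalkene with iodine cis to the carbinol carbon, the vinyl group and C6 being unaffected.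

Step 11
Reactants: 17 ethyl 2-(hydroxymethyl)acrylate
Product: 18 ethyl 2-{[(tert-butyldimethylsilyl)oxy]methyl}acrylate
Conditions: TBSCl, imidazole, CH2Cl2, 0 °C to rt
Reagents that add atoms: tert-butyldimethylsilyl chloride, CC(C)(C)[Si](C)(C)Cl
Why: Standard imidazole-promoted silylation of the primary allylic alcohol.

Step 12
Reactants: 18 ethyl 2-{[(tert-butyldimethylsilyl)oxy]methyl}acrylate
Product: 19 2-{[(tert-butyldimethylsilyl)oxy]methyl}acrylic acid
Conditions: LiOH, THF/H2O, 0 °C to rt; then cold 1 M HCl to pH 4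
Reagents that add atoms: lithium hydroxide, [Li+].[OH-]
Why: Saponification of the ethyl ester, the silyl ether surviving mild base and a brief cold acidification.

Step 13
Reactants: 16 (3S,4Z)-4-iodohexa-1,4-dien-3-ol; 19 2-{[(tert-butyldimethylsilyl)oxy]methyl}acrylic acid
Product: 20 (3S,4Z)-4-iodohexa-1,4-dien-3-yl 2-{[(tert-butyldimethylsilyl)oxy]methyl}acrylate
Conditions: DCC, DMAP (cat.), CH2Cl2, 0 °C to rt
Reagents that add atoms: none
Why: Steglich esterification acylates the secondary bis-allylic alcohol under neutral conditions that leave C6 and the vinyl iodide untouched.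

Step 14
Reactants: 20 (3S,4Z)-4-iodohexa-1,4-dien-3-yl 2-{[(tert-butyldimethylsilyl)oxy]methyl}acrylate
Product: 21 (S)-3-{[(tert-butyldimethylsilyl)oxy]methyl}-5-[(Z)-2-iodoprop-1-en-1-yl]furan-2(5H)-one
Conditions: second-generation Grubbs catalyst, (H2IMes)(PCy3)Cl2Ru=CHPh (5 mol %), toluene, 80 °C
Reagents that add atoms: none
Why: Ring-closing metathesis between the terminal vinyl group and the 1,1-disubstituted acrylate closes the butenolide (C7=C11) with loss of ethene, the trisubstituted iodoalkene being inert to the ruthenium carbene.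

Step 15
Reactants: 21 (S)-3-{[(tert-butyldimethylsilyl)oxy]methyl}-5-[(Z)-2-iodoprop-1-en-1-yl]furan-2(5H)-one
Product: 22 (S)-3-(hydroxymethyl)-5-[(Z)-2-iodoprop-1-en-1-yl]furan-2(5H)-one
Conditions: HF·pyridine, THF, 0 °C to rt
Reagents that add atoms: none
Why: Fluoride cleavage of the silyl ether under acidic, non-basic conditions does not endanger the base-labile C6–H of the butenolide.

**Union and endgame**

Step 16
Reactants: 22 (S)-3-(hydroxymethyl)-5-[(Z)-2-iodoprop-1-en-1-yl]furan-2(5H)-one; 10 (2R,3R)-3-ethynyl-2-{2-[(4-methoxybenzyl)oxy]ethyl}-2-methyloxirane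
Product: 23 (R)-3-(hydroxymethyl)-5-[(Z)-4-{(2R,3R)-3-[2-(4-methoxybenzyloxy)ethyl]-3-methyloxiran-2-yl}-2-methylbut-1-en-3-yn-1-yl]furan-2(5H)-one
Conditions: PdCl2(PPh3)2 (cat.), CuI (cat.), i-Pr2NH, degassed THF, 0 °C to rt
Reagents that add atoms: none
Why: Sonogashira coupling (oxidative addition of the vinyl iodide to zerovalent palladium, then transfer of the copper acetylide of 10) joins C3 to C4 with retention of alkene geometry, a short run at low temperature limiting epimerisation at C6 and ionisation of the propargylic epoxide (C6 is named R only through the change in priorities).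

Step 17
Reactants: 23 (the enyne of step 16)
Product: 24 (R)-3-(hydroxymethyl)-5-[(1Z,3Z)-4-{(2R,3R)-3-[2-(4-methoxybenzyloxy)ethyl]-3-methyloxiran-2-yl}-2-methylbuta-1,3-dien-1-yl]furan-2(5H)-one
Conditions: H2 (1 atm), Lindlar catalyst (Pd/CaCO3 poisoned with Pb(OAc)2), quinoline, EtOAc, rt
Reagents that add atoms: none
Why: Lindlar semi-hydrogenation delivers one equivalent of hydrogen syn to the C2≡C3 alkyne and completes the (2Z,4Z)-diene, with quinoline and interruption at one equivalent guarding against over-reduction and hydrogenolysis of the allylic epoxide.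

Step 18
Reactants: 24 (the Z,Z-diene alcohol of step 17)
Product: 25 (R)-3-(bromomethyl)-5-[(1Z,3Z)-4-{(2R,3R)-3-[2-(4-methoxybenzyloxy)ethyl]-3-methyloxiran-2-yl}-2-methylbuta-1,3-dien-1-yl]furan-2(5H)-one
Conditions: CBr4, PPh3, 2,6-lutidine, CH2Cl2, −20 °C to 0 °C
Reagents that add atoms: carbon tetrabromide, BrC(Br)(Br)Br
Why: The Appel reaction converts the primary allylic alcohol into the bromide at low temperature under essentially neutral conditions tolerated by the PMB ether and the epoxide.

Step 19
Reactants: 25 (the allylic bromide of step 18)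
Product: 26 (R)-3-(bromomethyl)-5-[(1Z,3Z)-4-{(2R,3R)-3-(2-hydroxyethyl)-3-methyloxiran-2-yl}-2-methylbuta-1,3-dien-1-yl]furan-2(5H)-one
Conditions: DDQ, CH2Cl2/pH 7 phosphate buffer, 0 °C
Reagents that add atoms: none
Why: Oxidative PMB cleavage by DDQ through the benzylic oxocarbenium ion under buffered conditions should leave the allylic bromide and the dienyl epoxide in place.

Step 20
Reactants: 26 (the primary alcohol of step 19)
Product: 27 (R)-3-(bromomethyl)-5-[(1Z,3Z)-2-methyl-4-{(2R,3R)-3-methyl-3-(2-oxoethyl)oxiran-2-yl}buta-1,3-dien-1-yl]furan-2(5H)-one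
Conditions: Dess–Martin periodinane, NaHCO3, CH2Cl2, 0 °C; used at once
Reagents that add atoms: none
Why: Buffered Dess–Martin oxidation gives the β,γ-epoxy aldehyde without the acid or base that would trigger elimination with epoxide opening.

Step 21
Reactants: 27 (the bromo aldehyde of step 20)
Product: 30 (1R,6R,7R,8S,10R)-1,10-epoxy-8-hydroxygermacra-2Z,4Z,11(13)-trien-12,6-olide, via allylchromium dichloride 28 (not isolated), via chromium alkoxide 29 (not isolated)
Conditions: CrCl2 (8 equiv), THF, rt, slow addition of 27 (final 2 mM); then H2O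
Reagents that add atoms: none
Why: Two equivalents of CrCl2 reduce the allylic C13–Br bond to the allylchromium 28, which adds through its γ-carbon C7 to the tethered aldehyde carbon C8 in a six-membered Zimmerman–Traxler chair, moving the double bond to C11=C13 and so unveiling the α-methylene-γ-butyrolactone. The closest known reaction types are the Nozaki–Hiyama–Kishi allylation in its intramolecular medium-ring form and the Barbier allylation of aldehydes with 5-substituted 3-(bromomethyl)furan-2(5H)-ones. The ten-membered carbocycle closes in a 10-exo-trig mode, the C8=O bond staying outside the new ring. C7 is controlled by the existing C6 stereocentre: the aldehyde reaches the butenolide face opposite the C5 dienyl substituent, giving the 6,7-trans lactone (7R). C8 is controlled by the chair, in which the aldehyde chain (C9) sits pseudo-equatorial, anti to C11 and away from the lactone ring, which gives the 8S carbinol that the final inverting esterification requires. The step needs γ- over α-attack (inherent to allylchromium; α-attack would give a twelve-membered ring), cyclisation over oligomerisation (slow addition, high dilution) and survival of the vinyl epoxide and β,γ-epoxy aldehyde, which the neutral non-basic medium and the much faster reduction of the allylic bromide should secure.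

Step 22
Reactants: 30 (the 8S alcohol of step 21); 3 (2S,3R)-2,3-dimethyloxirane-2-carboxylic acid
Product: 31 (1R,6R,7R,8R,10R)-8-[(2S,3R)-2,3-epoxy-2-methylbutanoyloxy]-1,10-epoxygermacra-2Z,4Z,11(13)-trien-12,6-olide (CNP0122107.1)
Conditions: PPh3, DIAD (betaine preformed), toluene, 0 °C to rt
Reagents that add atoms: none
Why: In this Mitsunobu esterification the preformed PPh3–DIAD betaine activates the 8S hydroxyl as an oxyphosphonium ion, which the carboxylate of 3 displaces by SN2 with inversion to give the 8R ester, while the neutral conditions spare the α-methylene lactone and both epoxides.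

**Compound list**

1 | (E)-2-methylbut-2-en-1-ol | C/C=C(\C)CO | starting material
2 | ((2R,3R)-2,3-dimethyloxiran-2-yl)methanol | OC[C@@]1(C)O[C@@H]1C | intermediate
3 | (2S,3R)-2,3-dimethyloxirane-2-carboxylic acid | OC(=O)[C@@]1(C)O[C@@H]1C | intermediate
4 | but-3-yn-1-ol | C#CCCO | starting material
5 | 1-[(but-3-yn-1-yloxy)methyl]-4-methoxybenzene | C#CCCOCc1ccc(OC)cc1 | intermediate
6 | (E)-dimethyl{4-[(4-methoxybenzyl)oxy]-2-methylbut-1-en-1-yl}alane | C[Al](C)/C=C(\C)CCOCc1ccc(OC)cc1 | intermediate (not isolated)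
7 | (E)-5-[(4-methoxybenzyl)oxy]-3-methylpent-2-en-1-ol | OC/C=C(\C)CCOCc1ccc(OC)cc1 | intermediate
8 | ((2R,3R)-3-{2-[(4-methoxybenzyl)oxy]ethyl}-3-methyloxiran-2-yl)methanol | OC[C@H]1O[C@]1(C)CCOCc1ccc(OC)cc1 | intermediate
9 | (2S,3R)-3-{2-[(4-methoxybenzyl)oxy]ethyl}-3-methyloxirane-2-carbaldehyde | O=C[C@H]1O[C@]1(C)CCOCc1ccc(OC)cc1 | intermediate
10 | (2R,3R)-3-ethynyl-2-{2-[(4-methoxybenzyl)oxy]ethyl}-2-methyloxirane | C#C[C@H]1O[C@]1(C)CCOCc1ccc(OC)cc1 | intermediate
11 | acrolein | C=CC=O | starting material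
12 | prop-1-yn-1-ylmagnesium bromide | CC#C[Mg]Br | starting material
13 | rac-hex-1-en-4-yn-3-ol | C=CC(O)C#CC | intermediate
14 | (S)-hex-1-en-4-yn-3-ol | O[C@@H](C=C)C#CC | intermediate
15 | sodium (S)-2,2-bis(2-methoxyethoxy)-3-methyl-5-vinyl-2,5-dihydro-1,2-oxaaluminol-2-uide (cyclic alkenylalanate) | [Na+].COCCO[Al-]1(OCCOC)O[C@@H](C=C)C=C1C | intermediate (not isolated)
16 | (3S,4Z)-4-iodohexa-1,4-dien-3-ol | O[C@@H](C=C)/C=C(\I)C | intermediate
17 | ethyl 2-(hydroxymethyl)acrylate | C=C(CO)C(=O)OCC | starting material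
18 | ethyl 2-{[(tert-butyldimethylsilyl)oxy]methyl}acrylate | C=C(CO[Si](C)(C)C(C)(C)C)C(=O)OCC | intermediate
19 | 2-{[(tert-butyldimethylsilyl)oxy]methyl}acrylic acid | C=C(CO[Si](C)(C)C(C)(C)C)C(=O)O | intermediate
20 | (3S,4Z)-4-iodohexa-1,4-dien-3-yl 2-{[(tert-butyldimethylsilyl)oxy]methyl}acrylate | C=C(CO[Si](C)(C)C(C)(C)C)C(=O)O[C@@H](C=C)/C=C(\I)C | intermediate
21 | (S)-3-{[(tert-butyldimethylsilyl)oxy]methyl}-5-[(Z)-2-iodoprop-1-en-1-yl]furan-2(5H)-one | O=C1O[C@@H](C=C1CO[Si](C)(C)C(C)(C)C)/C=C(\I)C | intermediate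
22 | (S)-3-(hydroxymethyl)-5-[(Z)-2-iodoprop-1-en-1-yl]furan-2(5H)-one | O=C1O[C@@H](C=C1CO)/C=C(\I)C | intermediate
23 | (R)-3-(hydroxymethyl)-5-[(Z)-4-{(2R,3R)-3-[2-(4-methoxybenzyloxy)ethyl]-3-methyloxiran-2-yl}-2-methylbut-1-en-3-yn-1-yl]furan-2(5H)-one | O=C1O[C@@H](C=C1CO)/C=C(C)\C#C[C@H]2O[C@]2(C)CCOCc3ccc(OC)cc3 | intermediate
24 | (R)-3-(hydroxymethyl)-5-[(1Z,3Z)-4-{(2R,3R)-3-[2-(4-methoxybenzyloxy)ethyl]-3-methyloxiran-2-yl}-2-methylbuta-1,3-dien-1-yl]furan-2(5H)-one | O=C1O[C@@H](C=C1CO)/C=C(C)\C=C/[C@H]2O[C@]2(C)CCOCc3ccc(OC)cc3 | intermediate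
25 | (R)-3-(bromomethyl)-5-[(1Z,3Z)-4-{(2R,3R)-3-[2-(4-methoxybenzyloxy)ethyl]-3-methyloxiran-2-yl}-2-methylbuta-1,3-dien-1-yl]furan-2(5H)-one | O=C1O[C@@H](C=C1CBr)/C=C(C)\C=C/[C@H]2O[C@]2(C)CCOCc3ccc(OC)cc3 | intermediate
26 | (R)-3-(bromomethyl)-5-[(1Z,3Z)-4-{(2R,3R)-3-(2-hydroxyethyl)-3-methyloxiran-2-yl}-2-methylbuta-1,3-dien-1-yl]furan-2(5H)-one | O=C1O[C@@H](C=C1CBr)/C=C(C)\C=C/[C@H]2O[C@]2(C)CCO | intermediate
27 | (R)-3-(bromomethyl)-5-[(1Z,3Z)-2-methyl-4-{(2R,3R)-3-methyl-3-(2-oxoethyl)oxiran-2-yl}buta-1,3-dien-1-yl]furan-2(5H)-one | O=C1O[C@@H](C=C1CBr)/C=C(C)\C=C/[C@H]2O[C@]2(C)CC=O | intermediate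
28 | allylchromium dichloride derived from 27 (CrCl2 on C13) | O=C1O[C@@H](C=C1C[Cr](Cl)Cl)/C=C(C)\C=C/[C@H]2O[C@]2(C)CC=O | intermediate (not isolated)
29 | dichlorochromium 8-alkoxide of 30 | C=C1C(=O)O[C@@H]2/C=C(C)\C=C/[C@H]3O[C@]3(C)C[C@H](O[Cr](Cl)Cl)[C@@H]12 | intermediate (not isolated)
30 | (1R,6R,7R,8S,10R)-1,10-epoxy-8-hydroxygermacra-2Z,4Z,11(13)-trien-12,6-olide | C=C1C(=O)O[C@@H]2/C=C(C)\C=C/[C@H]3O[C@]3(C)C[C@H](O)[C@@H]12 | intermediate
31 | (1R,6R,7R,8R,10R)-8-[(2S,3R)-2,3-epoxy-2-methylbutanoyloxy]-1,10-epoxygermacra-2Z,4Z,11(13)-trien-12,6-olide | C=C1C(=O)O[C@@H]2/C=C(C)\C=C/[C@H]3O[C@]3(C)C[C@@H](OC(=O)[C@@]3(C)O[C@@H]3C)[C@@H]12 | target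

**Step count and risks**

Total step count: 22. Longest linear sequence: 13 steps (steps 8, 9, 10, 13, 14, 15, 16, 17, 18, 19, 20, 21, 22).

Steps most likely to fail:

1. Step 21. The tether may force the aldehyde to present its other face in the ten-membered transition state (C9 over the lactone ring), overriding the chair preference and giving the C8 epimer. The fallback sets out from 27 and comes back at 31. The cyclisation is then taken through to (1R,6R,7R,8R,10R)-1,10-epoxy-8-hydroxygermacra-2Z,4Z,11(13)-trien-12,6-olide F1, which already has the C8 configuration of the target. F1 is acylated with retention by Steglich esterification with acid 3 (DCC, DMAP, CH2Cl2, 0 °C) in place of the inverting Mitsunobu reaction.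

2. Step 22. The oxyphosphonium ion of the hindered, ring-bound C8 carbinol may eliminate towards C7 or C9, or resist displacement by the α-quaternary carboxylate. The fallback sets out from 30 and comes back at 31. It inverts C8 by oxidation and reduction: buffered Dess–Martin oxidation of 30 (NaHCO3, CH2Cl2, 0 °C) to (1R,6R,7S,10R)-1,10-epoxy-8-oxogermacra-2Z,4Z,11(13)-trien-12,6-olide F2, then Luche reduction (NaBH4, CeCl3·7H2O, MeOH, −78 °C). Hydride is expected to arrive from the more exposed ring face, giving the 8R alcohol F1 described above, and Steglich acylation of F1 with 3 (DCC, DMAP) then gives 31.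

3. Step 17. Hydrogen uptake may not stop at the diene, or the allylic epoxide may be hydrogenolysed on palladium. The fallback sets out from 9 and 22 and comes back at 24; it joins two alkenes of fixed Z geometry and uses no alkyne. Aldehyde 9 is converted by Stork–Zhao olefination ((iodomethyl)triphenylphosphonium iodide, NaHMDS, THF/DMPU, −78 °C) into (2R,3R)-3-[(Z)-2-iodovinyl]-2-{2-[(4-methoxybenzyl)oxy]ethyl}-2-methyloxirane F3. Iodide 22 is converted by Miyaura borylation (B2pin2, PdCl2(PPh3)2, KOPh, toluene, 50 °C) into (R)-3-(hydroxymethyl)-5-[(E)-2-(4,4,5,5-tetramethyl-1,3,2-dioxaborolan-2-yl)prop-1-en-1-yl]furan-2(5H)-one F4 with retention of geometry. Suzuki coupling of F3 with F4 (Pd(PPh3)4, TlOEt, THF/H2O, rt) then gives 24.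

Further compounds
F1 | step 21 | (1R,6R,7R,8R,10R)-1,10-epoxy-8-hydroxygermacra-2Z,4Z,11(13)-trien-12,6-olide | C=C1C(=O)O[C@@H]2/C=C(C)\C=C/[C@H]3O[C@]3(C)C[C@@H](O)[C@@H]12
F2 | step 22 | (1R,6R,7S,10R)-1,10-epoxy-8-oxogermacra-2Z,4Z,11(13)-trien-12,6-olide | C=C1C(=O)O[C@@H]2/C=C(C)\C=C/[C@H]3O[C@]3(C)CC(=O)[C@@H]12
F3 | step 17 | (2R,3R)-3-[(Z)-2-iodovinyl]-2-{2-[(4-methoxybenzyl)oxy]ethyl}-2-methyloxirane | I/C=C\[C@H]1O[C@]1(C)CCOCc1ccc(OC)cc1
F4 | step 17 | (R)-3-(hydroxymethyl)-5-[(E)-2-(4,4,5,5-tetramethyl-1,3,2-dioxaborolan-2-yl)prop-1-en-1-yl]furan-2(5H)-one | O=C1O[C@@H](C=C1CO)/C=C(\B2OC(C)(C)C(C)(C)O2)C
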